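**Plan**
Atom labels follow the chromene: O1, C2, C3, C4, C4a, C5 to C8, C8a. Ring A is the benzene ring, ring B the 3-hydroxyphenyl group, ring C the pyran.
Cuts, in retrosynthetic order: the protecting group on the ring B oxygen; ring C at C4–C4a and O1–C2 (back to 3-methylbut-2-enal); ring A at C8–C8a and C5–C6; last, the bond from C6 to the ketone carbon.
Feature that allows the ring A cut: ketone C–C6–C7(O)–C8–CH2CH=CMe2 is the intact skeleton of 6-methylhept-5-en-2-one aroylated on its methyl carbon. The prenyl group already sits on the carbon that becomes C8, and C8a(O)–C4a–C5(O) has the oxidation pattern of a malonyl unit.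
Forward order: ring B is bought, the chain is joined by a crossed Claisen condensation, and ring A is built de novo by a [3+3] double acylation. Ring C is then annulated on C4a and the C8a oxygen, and deprotection ends the route.
Stereochemistry: none has to be set.

Key step: step 3

Remark: the SMILES carries no stereodescriptor and the structure has no stereocentre and no stereogenic double bond, so "single enantiomer" is read as the one achiral compound drawn.

Step 1
Reactants: 1 methyl 3-hydroxybenzoate
Product: 2 methyl 3-(methoxymethoxy)benzoate
Conditions: NaH, DMF, 0 °C; MOMCl, 0 °C → rt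
Reagents that add atoms: chloromethyl methyl ether (MOMCl), COCCl
Why: Williamson-type O-alkylation of the sodium phenoxide by the very reactive α-chloro ether should be clean, and the resulting acetal is inert to the hydride, amide and alkoxide bases of steps 2 and 3.

Step 2
Reactants: 2 methyl 3-(methoxymethoxy)benzoate, 3 6-methylhept-5-en-2-one
Product: 4 1-[3-(methoxymethoxy)phenyl]-7-methyloct-6-ene-1,3-dione
Conditions: NaH (2.5 equiv), THF, reflux, slow addition of 3; cold 1 M HCl to pH 5
Reagents that add atoms: none
Why: Crossed Claisen condensation with a non-enolisable aromatic ester: C-acylation is reversible under these conditions and drains to the methyl-side product, the only one that ends as an unhindered, fully delocalised sodium diketonate, while slow addition of 3 to ester and base keeps ketone self-aldolisation low.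

Step 3
Reactants: 4 1-[3-(methoxymethoxy)phenyl]-7-methyloct-6-ene-1,3-dione, 5 malonyl dichloride
Product: 10 [3-(methoxymethoxy)phenyl][2,4,6-trihydroxy-3-(3-methylbut-2-enyl)phenyl]methanone, via mono(silyl) enol ether 6 (not isolated), via bis(silyl) dienol ether 7 (not isolated), via pyranone 8 (not isolated), via triketo ester 9 (not isolated)
Conditions: (a) Me3SiCl, Et3N, toluene, rt, filter, evaporate; (b) LDA, THF, −78 °C, then Me3SiCl, −78 → 20 °C, evaporate (removes iPr2NH), pentane, filter; (c) slow addition to freshly distilled 5 (1.1 equiv), CH2Cl2 (0.02 M), −78 → 20 °C, evaporate; (d) Mg(OMe)2 (5 equiv), MeOH, reflux; cold 1 M HCl to pH 4; crude material carried through (a) to (d) without purification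
Reagents that add atoms: chlorotrimethylsilane, C[Si](C)(C)Cl (silyl groups of 6 and 7, none left in 10); magnesium methoxide, C[O-].C[O-].[Mg+2] (methoxy group of 9, none left in 10)
Why: Proposed new method: two-stage silylation converts 4 into the neutral, non-basic diene 7 (a lithium dianion would merely dehydrochlorinate 5 at its acidic CH2), whose terminal carbon, the future C8, is the most nucleophilic site and displaces the first chloride with loss of Me3SiCl to form C8–C8a. The second acid chloride is then captured inside the same molecule, either by C6 to give 10 at once or, more probably, by the adjacent C7 enol oxygen to give pyranone 8 (6-exo-trig O-acylation, second Me3SiCl lost). Magnesium methoxide opens 8 at the lactone carbonyl to the magnesium-chelated triketo ester 9, and the doubly activated C6 carbanion closes ring A on the ester carbon C5 by a 6-exo-trig Claisen (Dieckmann-type) condensation that loss of methanol and aromatisation render irreversible, so both channels end in 10. The closest known reaction types are the [3+3] cyclisations of 1,3-bis(silyl enol ethers) with 1,3-dielectrophiles, their terminal C-acylation by acid chlorides, pyranone formation from 1,3-dicarbonyl compounds and malonyl dichloride, and the alkoxide-induced isomerisation of 6-(2-oxoalkyl)-4-hydroxypyran-2-ones to acylphloroglucinols; their merger into one benzannulating operation on a γ-substituted diene is what is new. No stereocentre is created. Needed are terminal-before-central acylation (given by the vinylogous polarity of 7, whose aryl-side carbonyl has no α-hydrogen so that only one diene can form), 1:1 instead of 2:1 coupling (slow addition of 7 to a slight excess of 5 at high dilution) and Claisen instead of aldol folding of 9 (magnesium chelation plus the low electrophilicity of the conjugated aryl ketone at the far chain end).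

Step 4
Reactants: 10 [3-(methoxymethoxy)phenyl][2,4,6-trihydroxy-3-(3-methylbut-2-enyl)phenyl]methanone, 11 3-methylbut-2-enal
Product: 13 [5,7-dihydroxy-2,2-dimethyl-8-(3-methylbut-2-enyl)-2H-chromen-6-yl][3-(methoxymethoxy)phenyl]methanone, via quinone methide 12 (not isolated)
Conditions: ethylenediammonium diacetate (EDDA, 20 mol %), toluene, reflux
Reagents that add atoms: none
Why: Amine-salt-catalysed formal [3+3] chromene annulation (Knoevenagel-type attack of C4a, the only unsubstituted ring A carbon, on the iminium ion of 11, loss of the amine to quinone methide 12, then oxa-6π electrocyclisation), well known for acylphloroglucinols; closure on the C8a oxygen is expected to prevail because this is the one hydroxyl outside the hydrogen-bond chelate that the C5 and C7 hydroxyls share with the ketone, and the non-polar solvent leaves that chelate intact.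

Step 5
Reactants: 13 [5,7-dihydroxy-2,2-dimethyl-8-(3-methylbut-2-enyl)-2H-chromen-6-yl][3-(methoxymethoxy)phenyl]methanone
Product: 14 [5,7-dihydroxy-2,2-dimethyl-8-(3-methylbut-2-enyl)-2H-chromen-6-yl](3-hydroxyphenyl)methanone
Conditions: conc. HCl (cat.), MeOH, 40 °C, stopped at full conversion
Reagents that add atoms: none
Why: Acid-catalysed acetal exchange with methanol (standard MOM cleavage, routinely used on prenylated phenols) is much faster than protonation of the prenyl alkene or of the C3=C4 bond of a ring A that the aroyl group deactivates, so brief exposure should free only the ring B phenol.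

**Compound list**
1 | methyl 3-hydroxybenzoate | COC(=O)c1cccc(O)c1 | starting material
2 | methyl 3-(methoxymethoxy)benzoate | COCOc1cccc(C(=O)OC)c1 | intermediate
3 | 6-methylhept-5-en-2-one | CC(=O)CCC=C(C)C | starting material
4 | 1-[3-(methoxymethoxy)phenyl]-7-methyloct-6-ene-1,3-dione | COCOc1cccc(C(=O)CC(=O)CCC=C(C)C)c1 | intermediate
5 | malonyl dichloride | O=C(Cl)CC(=O)Cl | starting material
6 | 1-[3-(methoxymethoxy)phenyl]-7-methyl-3-(trimethylsilyloxy)octa-2,6-dien-1-one (enol ether geometry and silyl position mobile, without consequence) | COCOc1cccc(C(=O)C=C(O[Si](C)(C)C)CCC=C(C)C)c1 | intermediate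
7 | 1-[3-(methoxymethoxy)phenyl]-7-methyl-1,3-bis(trimethylsilyloxy)octa-1,3,6-triene (enol ether geometry not controlled, without consequence) | COCOc1cccc(C(O[Si](C)(C)C)=CC(O[Si](C)(C)C)=CCC=C(C)C)c1 | intermediate
8 | 4-hydroxy-6-{2-[3-(methoxymethoxy)phenyl]-2-oxoethyl}-5-(3-methylbut-2-enyl)-2H-pyran-2-one | O=C1C=C(O)C(CC=C(C)C)=C(CC(=O)c2cccc(OCOC)c2)O1 | intermediate
9 | methyl 7-[3-(methoxymethoxy)phenyl]-4-(3-methylbut-2-enyl)-3,5,7-trioxoheptanoate (drawn as the keto form; the prenyl-bearing carbon is configurationally labile) | COC(=O)CC(=O)C(CC=C(C)C)C(=O)CC(=O)c1cccc(OCOC)c1 | intermediate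
10 | [3-(methoxymethoxy)phenyl][2,4,6-trihydroxy-3-(3-methylbut-2-enyl)phenyl]methanone | CC(C)=CCc1c(O)cc(O)c(C(=O)c2cccc(OCOC)c2)c1O | intermediate
11 | 3-methylbut-2-enal | CC(C)=CC=O | starting material
12 | 3,5-dihydroxy-4-[3-(methoxymethoxy)benzoyl]-6-(3-methylbut-2-enylidene)-2-(3-methylbut-2-enyl)cyclohexa-2,4-dien-1-one (exocyclic alkene geometry mobile) | CC(C)=CC=C1C(=O)C(CC=C(C)C)=C(O)C(C(=O)c2cccc(OCOC)c2)=C1O | intermediate
13 | [5,7-dihydroxy-2,2-dimethyl-8-(3-methylbut-2-enyl)-2H-chromen-6-yl][3-(methoxymethoxy)phenyl]methanone | CC(C)=CCc1c(O)c(C(=O)c2cccc(OCOC)c2)c(O)c2c1OC(C)(C)C=C2 | intermediate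
14 | [5,7-dihydroxy-2,2-dimethyl-8-(3-methylbut-2-enyl)-2H-chromen-6-yl](3-hydroxyphenyl)methanone | CC(C)=CCc1c(O)c(C(=O)c2cccc(O)c2)c(O)c2c1OC(C)(C)C=C2 | target

Total step count: 5
Longest linear sequence: 5 steps (1 → 2 → 4 → 10 → 13 → 14)

**Steps most likely to fail**

1. Step 3 (the labelled step).
   - Risk: the diacid chloride may couple with two diene molecules or self-condense through loss of HCl. The open chain may suffer retro-Claisen cleavage by methoxide next to the prenyl-bearing carbon, or it may fold in the aldol sense onto the aryl ketone.
   - Fallback, known chemistry only: the two C–C bonds are made in two separate reactions with a malonyl unit whose ends are differentiated. Setting out from 4, diene 7 is prepared as in operations (a) and (b). It is acylated at its terminal carbon with methyl 3-chloro-3-oxopropanoate (CH2Cl2, −78 → 20 °C, aqueous NaHCO3 work-up), a known terminal C-acylation of bis(silyl enol ethers).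
   - The triketo ester 9 is now isolated and purified. It is then closed in a separate, biomimetic Claisen cyclisation (Mg(OMe)2, MeOH, reflux), which comes back to the route at 10. This fallback makes no compound outside the list (F0).

2. Step 4.
   - Risk: proton shifts between the ring oxygens and rotation about the exocyclic double bond of the quinone methide may allow ring closure on the C5 oxygen as well. That hydroxyl is released from the chelate whenever the C7 hydroxyl holds the ketone, so regiocontrol may be poor.
   - Fallback: the ring oxygen is fixed before the C–C bond is made. Setting out from 10, the C8a hydroxyl, the most acidic and the only unchelated one, is O-alkylated with 3-chloro-3-methylbut-1-yne (DBU, cat. CuCl2, MeCN, 0 °C). This gives the 1,1-dimethylpropargyl ether [2,6-dihydroxy-4-(2-methylbut-3-yn-2-yloxy)-3-(3-methylbut-2-enyl)phenyl][3-(methoxymethoxy)phenyl]methanone F1.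
   - Gold(I)-catalysed 6-endo-dig hydroarylation (Ph3PAuNTf2 cat., CH2Cl2, rt) then joins the alkyne terminus to C4a. The O–C bond is never broken and no quinone methide is passed. The fallback comes back to the route at 13.

3. Step 5.
   - Risk: protonation of the electron-rich C3=C4 bond leads to a C4 cation stabilised by three ring oxygens. This may compete with acetal cleavage and start methanol addition or dimerisation.
   - Fallback: the last two operations are exchanged so that acid never meets the chromene. Setting out from 10, the MOM group is removed first (conc. HCl cat., MeOH, 40 °C) to give (3-hydroxyphenyl)[2,4,6-trihydroxy-3-(3-methylbut-2-enyl)phenyl]methanone F2.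
   - The ring B phenol of F2, a lone hydroxyl on an acyl-substituted ring, is not nucleophilic enough at carbon to engage the iminium ion of 11. EDDA-catalysed annulation with 11 in refluxing toluene therefore proceeds on ring A alone, through 3,5-dihydroxy-4-(3-hydroxybenzoyl)-6-(3-methylbut-2-enylidene)-2-(3-methylbut-2-enyl)cyclohexa-2,4-dien-1-one F3. It comes back to the route directly at 14.

**Further compounds**
F0 | step 3 | none | none
F1 | step 4 | [2,6-dihydroxy-4-(2-methylbut-3-yn-2-yloxy)-3-(3-methylbut-2-enyl)phenyl][3-(methoxymethoxy)phenyl]methanone | C#CC(C)(C)Oc1cc(O)c(C(=O)c2cccc(OCOC)c2)c(O)c1CC=C(C)C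
F2 | step 5 | (3-hydroxyphenyl)[2,4,6-trihydroxy-3-(3-methylbut-2-enyl)phenyl]methanone | CC(C)=CCc1c(O)cc(O)c(C(=O)c2cccc(O)c2)c1O
F3 | step 5 | 3,5-dihydroxy-4-(3-hydroxybenzoyl)-6-(3-methylbut-2-enylidene)-2-(3-methylbut-2-enyl)cyclohexa-2,4-dien-1-one | CC(C)=CC=C1C(=O)C(CC=C(C)C)=C(O)C(C(=O)c2cccc(O)c2)=C1O
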